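Ring A is C1, C2, C3, C3a, C8a and ring B is C3a, C4–C8, C8a; α is the face of the C3a methyl group, β the other face. Ring B divides into a three-carbon unit C4–C5–C6 with oxygen on its central carbon C5 and a four-carbon unit C7–C8–C8a–C3a whose last two atoms belong to ring A, so it is the (4+3) adduct of an oxyallyl cation and a 2-vinylcyclopentene.
Retrosynthetic cuts, in order: the C8–O ester bond; both C–O bonds of the C5/C6 cis-diol (from a C5=C6 enone); the C1–isopropyl bond (from a C1 ketone); C8–O and C8a–H (reductive hydroxylation of a C7 enone); the C7 carbonyl (allylic oxidation); C3a–C4 and C6–C7 (the cycloaddition); the C8a–vinyl bond.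
Forward: ring A is bought as 3-methylcyclopentenone and becomes the silyloxy diene (steps 1–4); ring B closes in step 5; steps 6–11 move the oxidation pattern around ring B; steps 12–14 build the C1 carbinol; steps 15–18 add the ester and the diol and free the phenol.
Stereochemistry: a CBS reduction sets C1, whose α-silyloxy group sends the cation to the β face and so sets C3a. The α-methyl on C3a then directs H-8a and O-8 (both β), the β attack of the isopropyl group on C1 (after the first C1 centre has been erased as a ketone) and the β osmylation that fixes C5 and C6 together.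

Key step: step 5

Remarks on the chemistry:
- C6 (compounds 10–16) and C5 (compounds 11–16) are carried as epimer mixtures, because both carbons become trigonal in step 11; their SMILES leave these two centres open.
- i-PrMgCl (solution in THF) and 4-(benzyloxy)benzoyl chloride are taken as purchased.

Step 1
Reactants: 1 3-methylcyclopent-2-en-1-one
Product: 3 2-bromo-3-methylcyclopent-2-en-1-one, via 2,3-dibromo-3-methylcyclopentan-1-one 2 (not isolated)
Conditions: Br2, CH2Cl2, 0 °C; then Et3N, 0 °C → rt
Reagents that add atoms: bromine, BrBr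
Why: Bromine adds across the enone and Et3N then removes HBr from the α-bromo ketone (addition–elimination α-bromination of a cyclic enone), leaving the halogen on the carbon that becomes C8a.

Step 2
Reactants: 3 2-bromo-3-methylcyclopent-2-en-1-one
Product: 4 (S)-2-bromo-3-methylcyclopent-2-en-1-ol
Conditions: (R)-2-methyl-CBS-oxazaborolidine (cat.), BH3·SMe2, THF, −20 °C
Reagents that add atoms: none
Why: Corey–Bakshi–Shibata reduction in which the bromoalkene arm acts as the large and the CH2 arm as the small substituent, so the (R)-catalyst should deliver hydride to the face that gives the (S)-alcohol, the future α C1–O bond.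

Step 3
Reactants: 4 (S)-2-bromo-3-methylcyclopent-2-en-1-ol
Product: 5 (S)-[(2-bromo-3-methylcyclopent-2-en-1-yl)oxy](tert-butyl)dimethylsilane
Conditions: TBSCl, imidazole, DMF, rt
Reagents that add atoms: tert-butyldimethylsilyl chloride, CC(C)(C)[Si](C)(C)Cl
Why: Routine silylation of a secondary allylic alcohol gives a bulky ether that survives the coupling and the cycloaddition and later screens the α face.

Step 4
Reactants: 5 (S)-[(2-bromo-3-methylcyclopent-2-en-1-yl)oxy](tert-butyl)dimethylsilane; 6 potassium vinyltrifluoroborate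
Product: 7 (S)-tert-butyldimethyl[(3-methyl-2-vinylcyclopent-2-en-1-yl)oxy]silane
Conditions: PdCl2(dppf) (cat.), Cs2CO3, THF/H2O, 80 °C
Reagents that add atoms: potassium vinyltrifluoroborate (6), C=C[B-](F)(F)F.[K+]
Why: Suzuki–Miyaura coupling of an alkenyl bromide with a vinyltrifluoroborate attaches C8 and C7 to C8a and does not touch the allylic stereocentre.

Step 5
Reactants: 7 (S)-tert-butyldimethyl[(3-methyl-2-vinylcyclopent-2-en-1-yl)oxy]silane; 8 3-chlorobutan-2-one
Product: 10 (1S,3aR)-1-(tert-butyldimethylsilyloxy)-3a,6-dimethyl-2,3,3a,4,6,7-hexahydroazulen-5(1H)-one (1α-silyloxy, 3a α-methyl, C8=C8a alkene, C6 epimers), via 1-methyl-2-oxidoallyl cation 9 (not isolated)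
Conditions: Et3N, CF3CH2OH, 0 °C → rt, 8 in excess and added slowly
Reagents that add atoms: 3-chlorobutan-2-one (8), CC(Cl)C(C)=O
Why: Et3N enolizes 8 toward its methyl group and ionization of chloride in the fluorinated alcohol gives the oxyallyl cation 9, which adds across the diene termini C7 and C3a of 7; the closest known reaction type is the (4+3) cycloaddition of oxyallyl cations from α-haloketones, amine base and trifluoroethanol with 1,3-dienes. Ring B closes in this single intermolecular event, a concerted but asynchronous union of the four-carbon diene with the three-carbon cation in which the C6–C7 bond to the unhindered vinyl terminus leads and the C3a–C4 bond follows (in the stepwise limit a seven-membered closure of the enolate carbon C4 onto the tertiary allyl cation at C3a). The quaternary centre C3a is controlled by the C1 silyloxy group, which occupies the α face next to the diene and sends the cation to the β face, so the methyl ends α, cis to the silyloxy group; C6 forms as a mixture and needs no control because step 11 makes it trigonal. The step needs regioselectivity (CH2 terminus to C3a, CHMe terminus to C7), which should follow because the more substituted, more cation-stabilizing terminus pairs with the nucleophilic CH2 end of the diene while only the unsubstituted terminus can reach the fully substituted C3a. It also needs the seven-membered carbocycle to win over solvent capture and closure through oxygen, which the weakly nucleophilic, ionizing solvent and the excess of 8 favour.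

Step 6
Reactants: 10 hydroazulen-5-one cycloadduct
Product: 11 C5 alcohol (1α-silyloxy, 3a α-methyl, 6-methyl, C8=C8a; C5 and C6 epimers)
Conditions: NaBH4, MeOH, 0 °C
Reagents that add atoms: none
Why: Borohydride reduction of the only carbonyl group gives the C5 carbinol, whose configuration does not matter because this oxygen leaves in step 11.

Step 7
Reactants: 11 C5 alcohol
Product: 12 C5 acetate (1α-silyloxy, 5-acetoxy, 3a α-methyl, 6-methyl, C8=C8a)
Conditions: Ac2O, pyridine, DMAP (cat.), CH2Cl2, rt
Reagents that add atoms: acetic anhydride, CC(=O)OC(C)=O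
Why: DMAP-catalysed acetylation shields the C5 hydroxyl from the oxidants of steps 8 and 9 and turns it into the leaving group of step 11.

Step 8
Reactants: 12 C5 acetate
Product: 13 C7 enone (1α-silyloxy, 5-acetoxy, 3a α-methyl, 6-methyl, C7 ketone conjugated with C8=C8a)
Conditions: Rh2(cap)4 (dirhodium tetracaprolactamate, cat.), t-BuOOH (70% in water), 1,2-dichloroethane, 40 °C
Reagents that add atoms: tert-butyl hydroperoxide, CC(C)(C)OO
Why: Radical allylic oxidation of a cycloalkene to an enone with t-BuOOH should take its hydrogen from C7, the only allylic methylene (C3a has no hydrogen and the tertiary C1–H is screened by the silyl ether), as in the known conversion of cyclic allylic silyl ethers into γ-silyloxy enones, and the neutral medium should leave the β-acetoxy ketone intact.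

Step 9
Reactants: 13 C7 enone
Product: 15 8β-hydroxy-7-ketone with H-8a β (1α-silyloxy, 5-acetoxy, 3a α-methyl, 6-methyl, trans ring fusion), via C8 hydroperoxide 14 (not isolated)
Conditions: Mn(dpm)3 (tris(dipivaloylmethanato)manganese, cat.), PhSiH3, O2 (1 atm), i-PrOH/CH2Cl2, 0 °C; then P(OEt)3
Reagents that add atoms: dioxygen, O=O
Why: Mukaiyama-type reductive α-hydroxylation of an enone (hydrogen-atom transfer from a manganese hydride to the β-carbon, capture of the α-keto radical by O2, phosphite reduction of the hydroperoxide) should place the hydrogen on C8a and the oxygen on C8 from the β face, because the α face is covered by the C3a methyl and the C1 silyloxy group, and the resulting pseudo-equatorial 8β-hydroxyl is also the more stable epimer.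

Step 10
Reactants: 15 8β-hydroxy-7-ketone
Product: 16 8β-triisopropylsilyl ether (1α-tert-butyldimethylsilyloxy, 5-acetoxy, C7 ketone)
Conditions: i-Pr3SiOTf, 2,6-lutidine, CH2Cl2, −40 → 0 °C
Reagents that add atoms: triisopropylsilyl triflate, CC(C)[Si](C(C)C)(C(C)C)OS(=O)(=O)C(F)(F)F
Why: Silylation of the hindered α-ketol with a silyl triflate gives an ether that tolerates base and organometallic reagents and can be told apart from the smaller silyl ether at C1.

Step 11
Reactants: 16 8β-triisopropylsilyl ether
Product: 17 C5=C6 enone (1α-tert-butyldimethylsilyloxy, 3a α-methyl, 6-methyl, C7 ketone, 8β-triisopropylsilyloxy, H-8a β)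
Conditions: DBU, CH2Cl2, 0 °C → rt
Reagents that add atoms: none
Why: E1cB elimination of the β-acetoxy ketone through the C6 enolate can only give the C5=C6 double bond, which removes the C5 and C6 epimer mixtures in one operation.

Step 12
Reactants: 17 C5=C6 enone
Product: 18 C1 alcohol (1α-hydroxy, 8β-triisopropylsilyloxy, C5=C6–C7 enone)
Conditions: CSA (cat.), MeOH/CH2Cl2, 0 °C
Reagents that add atoms: none
Why: Acid-catalysed methanolysis discriminates silyl ethers by bulk, so the tert-butyldimethylsilyl ether at C1 should be cleaved while the triisopropylsilyl ether beside the C7 carbonyl stays.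

Step 13
Reactants: 18 C1 alcohol
Product: 19 1,7-diketone (C1 cyclopentanone, C5=C6–C7 enone, 8β-triisopropylsilyloxy, H-8a β)
Conditions: Dess–Martin periodinane, CH2Cl2, 0 °C → rt
Reagents that add atoms: none
Why: Dess–Martin oxidation of a secondary alcohol proceeds without base, so the C8a–H next to the new ketone should keep its configuration and the β-silyloxy group should not be eliminated.

Step 14
Reactants: 19 1,7-diketone; 20 isopropylmagnesium chloride
Product: 21 C1 carbinol (1α-hydroxy, 1β-isopropyl, C5=C6–C7 enone, 8β-triisopropylsilyloxy)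
Conditions: CeCl3, THF, −78 °C; then aq. NH4Cl
Reagents that add atoms: isopropylmagnesium chloride (20), CC(C)[Mg]Cl
Why: Imamoto organocerium addition, which suppresses enolization and reduction, should take the cyclopentanone C1 well before the C7 carbonyl (conjugated and flanked by the methyl-bearing C6 and the silyloxy-bearing C8) and should enter from the β face, opposite the C3a methyl and the C8 branch of ring B, so the hydroxyl ends α as in the target.

Step 15
Reactants: 21 C1 carbinol
Product: 22 C8 alcohol (1α-hydroxy, 1β-isopropyl, 8β-hydroxy, C5=C6–C7 enone)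
Conditions: HF·pyridine, pyridine, THF, 0 °C → rt
Reagents that add atoms: none
Why: Buffered fluoride desilylation frees the C8 hydroxyl without base, so the α-ketol should neither epimerize nor rearrange.

Step 16
Reactants: 22 C8 alcohol; 23 4-(benzyloxy)benzoyl chloride
Product: 24 C8 4-(benzyloxy)benzoate (1α-hydroxy, 1β-isopropyl, C5=C6–C7 enone)
Conditions: Et3N, DMAP (cat.), CH2Cl2, 0 °C → rt
Reagents that add atoms: 4-(benzyloxy)benzoyl chloride (23), O=C(Cl)c1ccc(OCc2ccccc2)cc1
Why: DMAP-catalysed acylation with an acid chloride acts on the only secondary hydroxyl, at C8, while the tertiary C1 hydroxyl is inert under these conditions.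

Step 17
Reactants: 24 C8 4-(benzyloxy)benzoate
Product: 25 5β,6β-diol (benzyl ether of the target)
Conditions: OsO4 (cat.), NMO, citric acid, t-BuOH/H2O, rt
Reagents that add atoms: osmium tetroxide, O=[Os](=O)(=O)=O; 4-methylmorpholine N-oxide, C[N+]1([O-])CCOCC1; water, O
Why: Upjohn dihydroxylation (citric acid variant for electron-poor alkenes) adds both oxygens syn to the only C=C bond from the β face, the α face at C5 being covered by the pseudo-axial C3a methyl, which gives the cis-diol with both hydroxyls β and the C6 methyl α.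

Step 18
Reactants: 25 5β,6β-diol
Product: 26 CNP0241001.1
Conditions: H2 (1 atm), Pd/C, EtOAc, rt
Reagents that add atoms: none
Why: Hydrogenolysis of the benzyl aryl ether over palladium under neutral conditions frees the phenol and should leave the ester, the ketone and the alcohols alone.

Compound list
1 | 3-methylcyclopent-2-en-1-one | CC1=CC(=O)CC1 | starting material
2 | 2,3-dibromo-3-methylcyclopentan-1-one (racemic, formed in the flask) | CC1(Br)CCC(=O)C1Br | intermediate
3 | 2-bromo-3-methylcyclopent-2-en-1-one | CC1=C(Br)C(=O)CC1 | intermediate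
4 | (S)-2-bromo-3-methylcyclopent-2-en-1-ol | O[C@H]1CCC(C)=C1Br | intermediate
5 | (S)-[(2-bromo-3-methylcyclopent-2-en-1-yl)oxy](tert-butyl)dimethylsilane | CC(C)(C)[Si](C)(C)O[C@H]1CCC(C)=C1Br | intermediate
6 | potassium vinyltrifluoroborate | C=C[B-](F)(F)F.[K+] | starting material
7 | (S)-tert-butyldimethyl[(3-methyl-2-vinylcyclopent-2-en-1-yl)oxy]silane | CC(C)(C)[Si](C)(C)O[C@H]1CCC(C)=C1C=C | intermediate
8 | 3-chlorobutan-2-one (racemic) | CC(Cl)C(C)=O | starting material
9 | 1-methyl-2-oxidoallyl cation (formed in the flask) | C[CH+]C([O-])=C | intermediate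
10 | (1S,3aR)-1-(tert-butyldimethylsilyloxy)-3a,6-dimethyl-2,3,3a,4,6,7-hexahydroazulen-5(1H)-one, C6 epimers | CC(C)(C)[Si](C)(C)O[C@H]1CC[C@]2(C)CC(=O)C(C)CC=C12 | intermediate
11 | C5 alcohol of 10, C5 and C6 epimers | CC(C)(C)[Si](C)(C)O[C@H]1CC[C@]2(C)CC(O)C(C)CC=C12 | intermediate
12 | C5 acetate of 11 | CC(C)(C)[Si](C)(C)O[C@H]1CC[C@]2(C)CC(OC(C)=O)C(C)CC=C12 | intermediate
13 | C7 enone: 1α-silyloxy, 5-acetoxy, 3a α-methyl, 6-methyl, 7-oxo, C8=C8a | CC(C)(C)[Si](C)(C)O[C@H]1CC[C@]2(C)CC(OC(C)=O)C(C)C(=O)C=C12 | intermediate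
14 | 8β-hydroperoxy-7-ketone, H-8a β (formed in the flask) | CC(C)(C)[Si](C)(C)O[C@H]1CC[C@]2(C)CC(OC(C)=O)C(C)C(=O)[C@H](OO)[C@H]21 | intermediate
15 | 8β-hydroxy-7-ketone, H-8a β, trans-fused | CC(C)(C)[Si](C)(C)O[C@H]1CC[C@]2(C)CC(OC(C)=O)C(C)C(=O)[C@H](O)[C@H]21 | intermediate
16 | 8β-triisopropylsilyl ether of 15 | CC(C)(C)[Si](C)(C)O[C@H]1CC[C@]2(C)CC(OC(C)=O)C(C)C(=O)[C@H](O[Si](C(C)C)(C(C)C)C(C)C)[C@H]21 | intermediate
17 | C5=C6 enone: 1α-tert-butyldimethylsilyloxy, 8β-triisopropylsilyloxy, 7-oxo | CC(C)(C)[Si](C)(C)O[C@H]1CC[C@]2(C)CC=C(C)C(=O)[C@H](O[Si](C(C)C)(C(C)C)C(C)C)[C@H]21 | intermediate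
18 | C1 alcohol: 1α-hydroxy, 8β-triisopropylsilyloxy, C5=C6–C7 enone | O[C@H]1CC[C@]2(C)CC=C(C)C(=O)[C@H](O[Si](C(C)C)(C(C)C)C(C)C)[C@H]21 | intermediate
19 | 1,7-diketone: C1 ketone, C5=C6–C7 enone, 8β-triisopropylsilyloxy | O=C1CC[C@]2(C)CC=C(C)C(=O)[C@H](O[Si](C(C)C)(C(C)C)C(C)C)[C@H]21 | intermediate
20 | isopropylmagnesium chloride | CC(C)[Mg]Cl | starting material
21 | C1 carbinol: 1α-hydroxy, 1β-isopropyl, 8β-triisopropylsilyloxy, C5=C6–C7 enone | CC(C)[C@]1(O)CC[C@]2(C)CC=C(C)C(=O)[C@H](O[Si](C(C)C)(C(C)C)C(C)C)[C@H]21 | intermediate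
22 | C8 alcohol: 1α,8β-dihydroxy, 1β-isopropyl, C5=C6–C7 enone | CC(C)[C@]1(O)CC[C@]2(C)CC=C(C)C(=O)[C@H](O)[C@H]21 | intermediate
23 | 4-(benzyloxy)benzoyl chloride | O=C(Cl)c1ccc(OCc2ccccc2)cc1 | starting material
24 | C8 4-(benzyloxy)benzoate of 22 | CC(C)[C@]1(O)CC[C@]2(C)CC=C(C)C(=O)[C@H](OC(=O)c3ccc(OCc4ccccc4)cc3)[C@H]21 | intermediate
25 | 5β,6β-diol, benzyl ether of the target | CC(C)[C@]1(O)CC[C@]2(C)C[C@H](O)[C@](C)(O)C(=O)[C@H](OC(=O)c3ccc(OCc4ccccc4)cc3)[C@H]21 | intermediate
26 | CNP0241001.1, (1R,3aR,5S,6S,8R,8aS)-1,5,6-trihydroxy-1-isopropyl-3a,6-dimethyl-7-oxodecahydroazulen-8-yl 4-hydroxybenzoate | CC(C)[C@]1(O)CC[C@]2(C)C[C@H](O)[C@](C)(O)C(=O)[C@H](OC(=O)c3ccc(O)cc3)[C@H]21 | target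

Total step count: 18
Longest linear sequence: 18 steps (1 → 26)

Steps most likely to fail

Step 5. The cation may be lost to solvent capture or close through oxygen before it meets the diene, whose s-cis geometry is disfavoured by the C3a methyl. Bond formation may also occur with the termini exchanged or on the α face. The fallback sets out from diene 7 and returns at 10. The symmetrical, chlorine-stabilized 1,3-dichloro-oxyallyl cation from 1,1,3-trichloroacetone (NaOCH2CF3, CF3CH2OH) should add without any regiochemical question and give the 4,6-dichloro cycloadduct F1. Zn–Cu couple with NH4Cl in MeOH removes both chlorines to give the C6-unsubstituted hydroazulen-5-one F2. LiN(i-Pr)2 in THF at −78 °C should then deprotonate C6 and not the neopentyl C4, and MeI delivers 10, so the methyl group enters after the ring is closed.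

Step 8. Hydrogen abstraction may occur at C1–H, which would lead to loss of the silyl ether. The enone may also be oxidized further, or acetic acid may be lost from the product under the reaction conditions. The fallback sets out from acetate 12 and returns at enone 13. Photo-oxygenation (O2, hν, tetraphenylporphyrin, CH2Cl2) is a Schenck ene reaction that should bond oxygen to C8a and take its hydrogen from C7, the only hydrogen-bearing allylic carbon on the crowded side of the alkene, giving the C8a hydroperoxide with a C7=C8 double bond F3. PPh3 in the same flask reduces it to the tertiary allylic alcohol F4. Pyridinium chlorochromate in CH2Cl2 then effects the oxidative 1,3-transposition of the tertiary allylic alcohol (Babler–Dauben), which gives 13.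

Step 14. The isopropyl reagent may add 1,2 or 1,4 to the C7 enone, reduce or enolize the C1 ketone, or attack partly from the α face. The fallback sets out from 17 and returns at 21; in it C1 is the only carbonyl group when the isopropyl group enters. Luche reduction (NaBH4, CeCl3·7H2O, MeOH) gives the C7 allylic alcohol F5, and 4-methoxybenzyl trichloroacetimidate with La(OTf)3 (cat.) gives its 4-methoxybenzyl ether F6. CSA in MeOH frees the C1 alcohol F7, and Dess–Martin periodinane gives the C1 ketone F8. i-PrMgCl with CeCl3 at −78 °C gives the C1 carbinol F9. DDQ in wet CH2Cl2 removes the 4-methoxybenzyl group to give the allylic alcohol F10, and MnO2 oxidizes only this allylic hydroxyl to give 21.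

Further compounds
F1 | step 5 | 4,6-dichloro cycloadduct: 1α-silyloxy, 3a α-methyl, 5-oxo, C8=C8a | CC(C)(C)[Si](C)(C)O[C@H]1CC[C@]2(C)C(Cl)C(=O)C(Cl)CC=C12
F2 | step 5 | (1S,3aR)-1-(tert-butyldimethylsilyloxy)-3a-methyl-2,3,3a,4,6,7-hexahydroazulen-5(1H)-one | CC(C)(C)[Si](C)(C)O[C@H]1CC[C@]2(C)CC(=O)CCC=C12
F3 | step 8 | C8a hydroperoxide with C7=C8 double bond, 5-acetoxy, 1α-silyloxy | CC(C)(C)[Si](C)(C)O[C@H]1CC[C@]2(C)CC(OC(C)=O)C(C)C=C[C@@]12OO
F4 | step 8 | C8a tertiary allylic alcohol with C7=C8 double bond, 5-acetoxy, 1α-silyloxy | CC(C)(C)[Si](C)(C)O[C@H]1CC[C@]2(C)CC(OC(C)=O)C(C)C=C[C@@]12O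
F5 | step 14 | C7 allylic alcohol of 17 (C7 epimers) | CC(C)(C)[Si](C)(C)O[C@H]1CC[C@]2(C)CC=C(C)C(O)[C@H](O[Si](C(C)C)(C(C)C)C(C)C)[C@H]21
F6 | step 14 | C7 4-methoxybenzyl ether of F5 | CC(C)(C)[Si](C)(C)O[C@H]1CC[C@]2(C)CC=C(C)C(OCc3ccc(OC)cc3)[C@H](O[Si](C(C)C)(C(C)C)C(C)C)[C@H]21
F7 | step 14 | C1 alcohol: 1α-hydroxy, 7-(4-methoxybenzyloxy), 8β-triisopropylsilyloxy | O[C@H]1CC[C@]2(C)CC=C(C)C(OCc3ccc(OC)cc3)[C@H](O[Si](C(C)C)(C(C)C)C(C)C)[C@H]21
F8 | step 14 | C1 ketone: 7-(4-methoxybenzyloxy), 8β-triisopropylsilyloxy | O=C1CC[C@]2(C)CC=C(C)C(OCc3ccc(OC)cc3)[C@H](O[Si](C(C)C)(C(C)C)C(C)C)[C@H]21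
F9 | step 14 | C1 carbinol: 1α-hydroxy, 1β-isopropyl, 7-(4-methoxybenzyloxy), 8β-triisopropylsilyloxy | CC(C)[C@]1(O)CC[C@]2(C)CC=C(C)C(OCc3ccc(OC)cc3)[C@H](O[Si](C(C)C)(C(C)C)C(C)C)[C@H]21
F10 | step 14 | C7 allylic alcohol: 1α-hydroxy, 1β-isopropyl, 7-hydroxy, 8β-triisopropylsilyloxy | CC(C)[C@]1(O)CC[C@]2(C)CC=C(C)C(O)[C@H](O[Si](C(C)C)(C(C)C)C(C)C)[C@H]21
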